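**Strategy.** The 1,4-benzodioxine ring (O1–C2(aryl)–C3(CH2OH)–O4–C4a–C8a) is cut at the aryl ether bond O4–C4a, the oxygen on C3 that sits meta to the chromone. The key step, a palladium-catalysed intramolecular aryl etherification, exploits the ortho relationship of C8a–O1 and C4a on the benzo ring: the O1–C2 ether, already in place, holds the C3 hydroxyl next to a C4a bromide, so the dioxane ring closes with both stereocentres untouched. Its precursor is a threo (1R,2R) 1-aryl-1-(2-bromo-4-formylphenoxy)propane-2,3-diol, made from (R)-glyceraldehyde acetonide by Felkin–Anh arylation and Mitsunobu inversion. The aldehyde then carries the flavonol through a Claisen–Schmidt/Algar–Flynn–Oyamada sequence, and hydrogenolysis frees the phenols.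

Key step: step 4

Remark: ketone 9 and aldehyde 2 are taken as catalogue compounds, 2 being distilled just before use; in the open-chain compounds the propane chain is numbered C1 (benzylic), C2, C3.

**Step 1**
Reactants: 1 1-(benzyloxy)-4-bromo-2-methoxybenzene; 2 (R)-2,2-dimethyl-1,3-dioxolane-4-carbaldehyde
Product: 4 (S)-[4-(benzyloxy)-3-methoxyphenyl][(4R)-2,2-dimethyl-1,3-dioxolan-4-yl]methanol, via arylmagnesium bromide 3 (not isolated)
Conditions: Mg, cat. I2, THF, 45 °C; then 2, THF, −78 → −20 °C; H2O work-up; chromatography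
Reagents that add atoms: none
Why: Grignard formation followed by 1,2-addition to the α-alkoxy aldehyde under Felkin–Anh (non-chelation) control, with the dioxolane C–O bond anti to the incoming aryl group, should favour the anti carbinol with the new centre (S), while C4 (R) comes unchanged from 2; the minor syn epimer is removed by chromatography.

**Step 2**
Reactants: 4 (S)-[4-(benzyloxy)-3-methoxyphenyl][(4R)-2,2-dimethyl-1,3-dioxolan-4-yl]methanol; 5 3-bromo-4-hydroxybenzaldehyde
Product: 6 3-bromo-4-{(R)-[4-(benzyloxy)-3-methoxyphenyl][(4R)-2,2-dimethyl-1,3-dioxolan-4-yl]methoxy}benzaldehyde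
Conditions: PPh3, diisopropyl azodicarboxylate (DIAD), toluene, 0 °C → rt
Reagents that add atoms: none
Why: Mitsunobu etherification: the acidic phenol 5 should displace the benzylic oxyphosphonium in an SN2 step with inversion, turning the (S) carbinol into the (R) aryl ether (threo), the inductively withdrawing dioxolane oxygen next to the reacting carbon disfavouring ionization.

**Step 3**
Reactants: 6 3-bromo-4-{(R)-[4-(benzyloxy)-3-methoxyphenyl][(4R)-2,2-dimethyl-1,3-dioxolan-4-yl]methoxy}benzaldehyde
Product: 7 3-bromo-4-{[(1R,2R)-1-[4-(benzyloxy)-3-methoxyphenyl]-2,3-dihydroxypropyl]oxy}benzaldehyde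
Conditions: AcOH/H2O (4:1), 45 °C
Reagents that add atoms: none
Why: Acid-catalysed hydrolysis of the isopropylidene ketal in aqueous acetic acid should free the 2,3-diol while the benzyl ether, the aldehyde and the benzylic aryl ether, whose cation is destabilised by the neighbouring oxygen, stay intact and no stereocentre is touched.

**Step 4**
Reactants: 7 3-bromo-4-{[(1R,2R)-1-[4-(benzyloxy)-3-methoxyphenyl]-2,3-dihydroxypropyl]oxy}benzaldehyde
Product: 8 (2R,3R)-2-[4-(benzyloxy)-3-methoxyphenyl]-3-(hydroxymethyl)-2,3-dihydro-1,4-benzodioxine-6-carbaldehyde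
Conditions: Pd(OAc)2 (cat.), 2-(di-tert-butylphosphino)-1,1'-binaphthyl (cat.), Cs2CO3, toluene, 70 °C
Reagents that add atoms: none
Why: Zerovalent palladium should insert into the C–Br bond ortho to the aryl ether oxygen, carbonate-assisted exchange of bromide for the C2 secondary alkoxide should give a seven-membered aryl(alkoxo)palladium chelate, and C(sp2)–O reductive elimination then forms the O4–C4a bond. The closest known reaction type is the palladium-catalysed intramolecular C–O cross-coupling of aryl halides with primary and secondary alcohols (Buchwald–Hartwig-type etherification), which is established for 1,4-benzodioxanes. The dioxane ring closes as a six-membered ring in a 6-exo sense, by reductive elimination from the seven-membered palladacycle. No stereocentre is formed or broken, because the C–O bonds at both carbinol carbons stay intact, so the threo (1R,2R) diol ether maps onto the trans (2R,3R) ring. The step needs the secondary hydroxyl to react in preference to the primary one and reductive elimination to outrun β-hydride elimination; the 1,2-relationship of ether oxygen and secondary hydroxyl (six- against seven-membered ring) secures the first and the bulky electron-rich di-tert-butyl biaryl phosphine the second. The mild carbonate base should spare the aldehyde and keep the alkoxide concentration too low for an O-to-O aryl shift (Smiles rearrangement) at the formyl-activated ring.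

**Step 5**
Reactants: 8 (2R,3R)-2-[4-(benzyloxy)-3-methoxyphenyl]-3-(hydroxymethyl)-2,3-dihydro-1,4-benzodioxine-6-carbaldehyde; 9 1-[2,4-bis(benzyloxy)-6-hydroxyphenyl]ethan-1-one
Product: 12 5,7-bis(benzyloxy)-2-[(2R,3R)-2-[4-(benzyloxy)-3-methoxyphenyl]-3-(hydroxymethyl)-2,3-dihydro-1,4-benzodioxin-6-yl]-3-hydroxy-4H-chromen-4-one, via chalcone 10 (not isolated), via 3-hydroxyflavanone 11 (not isolated)
Conditions: KOH, EtOH/THF, rt; then aq. NaOH, 30% H2O2, 0 °C → rt
Reagents that add atoms: hydrogen peroxide, OO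
Why: Claisen–Schmidt condensation should give the (E)-2'-hydroxychalcone, which alkaline hydrogen peroxide converts in the same flask by the Algar–Flynn–Oyamada reaction (oxidative 6-endo cyclization to the 3-hydroxyflavanone, then dehydrogenation) into the flavonol; the transient chromanone stereocentres vanish on aromatization and the benzodioxine centres are not involved.

**Step 6**
Reactants: 12 5,7-bis(benzyloxy)-2-[(2R,3R)-2-[4-(benzyloxy)-3-methoxyphenyl]-3-(hydroxymethyl)-2,3-dihydro-1,4-benzodioxin-6-yl]-3-hydroxy-4H-chromen-4-one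
Product: 13 3,5,7-trihydroxy-2-[(2R,3R)-2-(4-hydroxy-3-methoxyphenyl)-3-(hydroxymethyl)-2,3-dihydro-1,4-benzodioxin-6-yl]-4H-chromen-4-one
Conditions: H2 (1 atm), Pd/C, THF/MeOH, rt
Reagents that add atoms: none
Why: Hydrogenolysis of the three aryl benzyl ethers over palladium on carbon should free the phenols, the primary benzylic C–O bonds reacting far faster than the secondary cyclic C2–O1 ether or the C2=C3 bond of the flavonol, so both stereocentres persist.

**Compound list**

1 | 1-(benzyloxy)-4-bromo-2-methoxybenzene | COc1cc(Br)ccc1OCc1ccccc1 | starting material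
2 | (R)-2,2-dimethyl-1,3-dioxolane-4-carbaldehyde | O=C[C@H]1COC(C)(C)O1 | starting material
3 | [4-(benzyloxy)-3-methoxyphenyl]magnesium bromide | COc1cc([Mg]Br)ccc1OCc1ccccc1 | intermediate
4 | (S)-[4-(benzyloxy)-3-methoxyphenyl][(4R)-2,2-dimethyl-1,3-dioxolan-4-yl]methanol (anti) | COc1cc([C@H](O)[C@H]2COC(C)(C)O2)ccc1OCc1ccccc1 | intermediate
5 | 3-bromo-4-hydroxybenzaldehyde | O=Cc1ccc(O)c(Br)c1 | starting material
6 | 3-bromo-4-{(R)-[4-(benzyloxy)-3-methoxyphenyl][(4R)-2,2-dimethyl-1,3-dioxolan-4-yl]methoxy}benzaldehyde | COc1cc([C@@H](Oc2ccc(C=O)cc2Br)[C@H]2COC(C)(C)O2)ccc1OCc1ccccc1 | intermediate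
7 | 3-bromo-4-{[(1R,2R)-1-[4-(benzyloxy)-3-methoxyphenyl]-2,3-dihydroxypropyl]oxy}benzaldehyde | COc1cc([C@@H](Oc2ccc(C=O)cc2Br)[C@H](O)CO)ccc1OCc1ccccc1 | intermediate
8 | (2R,3R)-2-[4-(benzyloxy)-3-methoxyphenyl]-3-(hydroxymethyl)-2,3-dihydro-1,4-benzodioxine-6-carbaldehyde | COc1cc([C@H]2Oc3ccc(C=O)cc3O[C@@H]2CO)ccc1OCc1ccccc1 | intermediate
9 | 1-[2,4-bis(benzyloxy)-6-hydroxyphenyl]ethan-1-one | CC(=O)c1c(O)cc(OCc2ccccc2)cc1OCc1ccccc1 | starting material
10 | (E)-1-[2,4-bis(benzyloxy)-6-hydroxyphenyl]-3-[(2R,3R)-2-[4-(benzyloxy)-3-methoxyphenyl]-3-(hydroxymethyl)-2,3-dihydro-1,4-benzodioxin-6-yl]prop-2-en-1-one | COc1cc([C@H]2Oc3ccc(/C=C/C(=O)c4c(O)cc(OCc5ccccc5)cc4OCc4ccccc4)cc3O[C@@H]2CO)ccc1OCc1ccccc1 | intermediate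
11 | 5,7-bis(benzyloxy)-2-[(2R,3R)-2-[4-(benzyloxy)-3-methoxyphenyl]-3-(hydroxymethyl)-2,3-dihydro-1,4-benzodioxin-6-yl]-3-hydroxy-2,3-dihydro-4H-chromen-4-one (trans at the chromanone C2/C3, both diastereomers) | COc1cc([C@H]2Oc3ccc(C4Oc5cc(OCc6ccccc6)cc(OCc6ccccc6)c5C(=O)C4O)cc3O[C@@H]2CO)ccc1OCc1ccccc1 | intermediate
12 | 5,7-bis(benzyloxy)-2-[(2R,3R)-2-[4-(benzyloxy)-3-methoxyphenyl]-3-(hydroxymethyl)-2,3-dihydro-1,4-benzodioxin-6-yl]-3-hydroxy-4H-chromen-4-one | COc1cc([C@H]2Oc3ccc(-c4oc5cc(OCc6ccccc6)cc(OCc6ccccc6)c5c(=O)c4O)cc3O[C@@H]2CO)ccc1OCc1ccccc1 | intermediate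
13 | 3,5,7-trihydroxy-2-[(2R,3R)-2-(4-hydroxy-3-methoxyphenyl)-3-(hydroxymethyl)-2,3-dihydro-1,4-benzodioxin-6-yl]-4H-chromen-4-one | COc1cc([C@H]2Oc3ccc(-c4oc5cc(O)cc(O)c5c(=O)c4O)cc3O[C@@H]2CO)ccc1O | target

**Total step count:** 6
**Longest linear sequence:** 6 steps (1 → 13)

**Steps most likely to fail**

Step 5. The 6'-benzyloxy group of the chalcone may divert the oxidative cyclization into the five-membered (5-exo, benzofuranone-forming) mode, so that the six-membered flavonol closure is outcompeted. The fallback sets out from chalcone 10, isolated by stopping step 5 before the peroxide is added. Catalytic I2 in DMSO at 120 °C should give, by oxa-Michael closure and dehydrogenation, the flavone 5,7-bis(benzyloxy)-2-[(2R,3R)-2-[4-(benzyloxy)-3-methoxyphenyl]-3-(hydroxymethyl)-2,3-dihydro-1,4-benzodioxin-6-yl]-4H-chromen-4-one F1. Dimethyldioxirane in acetone/CH2Cl2 at 0 °C, followed by catalytic p-TsOH, should epoxidize the chromone C2=C3 bond and open the epoxide to the 3-hydroxyflavone, which comes back to the route at 12.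

Step 2. Partial ionization of the electron-rich benzylic oxyphosphonium (SN1 leakage) may erode the inversion, and displacement at the hindered carbinol by an ortho-substituted phenol may be slow; a weak anti preference in step 1 would add to the loss. The fallback sets out from 4 (or from the unseparated carbinol mixture of step 1). Dess–Martin periodinane with NaHCO3 in CH2Cl2 should give the ketone [4-(benzyloxy)-3-methoxyphenyl][(4R)-2,2-dimethyl-1,3-dioxolan-4-yl]methanone F2. Reduction with LiBH(s-Bu)3 in THF at −78 °C under Felkin–Anh control should give the syn carbinol (R)-[4-(benzyloxy)-3-methoxyphenyl][(4R)-2,2-dimethyl-1,3-dioxolan-4-yl]methanol F3. Its sodium alkoxide (NaH, DMF, 0 °C → rt) should displace fluoride from 3-bromo-4-fluorobenzaldehyde by SNAr para to the formyl group, with retention at the carbinol carbon, and comes back to the route at 6.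

Step 4. β-Hydride elimination from the palladium alkoxide (hydrodebromination together with oxidation of the carbinol) and competing closure through the primary hydroxyl may consume the diol. The fallback sets out from 7. TBSCl and imidazole in CH2Cl2 at 0 °C should silylate only the primary hydroxyl to give 3-bromo-4-{[(1R,2R)-1-[4-(benzyloxy)-3-methoxyphenyl]-3-[(tert-butyldimethylsilyl)oxy]-2-hydroxypropyl]oxy}benzaldehyde F4. An Ullmann-type etherification (CuI, 1,10-phenanthroline, Cs2CO3, toluene, 110 °C), in which the monovalent copper alkoxide has no easy β-hydride path, should close the ring to (2R,3R)-2-[4-(benzyloxy)-3-methoxyphenyl]-3-{[(tert-butyldimethylsilyl)oxy]methyl}-2,3-dihydro-1,4-benzodioxine-6-carbaldehyde F5. Bu4NF in THF should then remove the silyl group, and the fallback comes back to the route at 8.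

**Further compounds**

F1 | step 5 | 5,7-bis(benzyloxy)-2-[(2R,3R)-2-[4-(benzyloxy)-3-methoxyphenyl]-3-(hydroxymethyl)-2,3-dihydro-1,4-benzodioxin-6-yl]-4H-chromen-4-one | COc1cc([C@H]2Oc3ccc(-c4cc(=O)c5c(OCc6ccccc6)cc(OCc6ccccc6)cc5o4)cc3O[C@@H]2CO)ccc1OCc1ccccc1
F2 | step 2 | [4-(benzyloxy)-3-methoxyphenyl][(4R)-2,2-dimethyl-1,3-dioxolan-4-yl]methanone | COc1cc(C(=O)[C@H]2COC(C)(C)O2)ccc1OCc1ccccc1
F3 | step 2 | (R)-[4-(benzyloxy)-3-methoxyphenyl][(4R)-2,2-dimethyl-1,3-dioxolan-4-yl]methanol (syn) | COc1cc([C@@H](O)[C@H]2COC(C)(C)O2)ccc1OCc1ccccc1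
F4 | step 4 | 3-bromo-4-{[(1R,2R)-1-[4-(benzyloxy)-3-methoxyphenyl]-3-[(tert-butyldimethylsilyl)oxy]-2-hydroxypropyl]oxy}benzaldehyde | COc1cc([C@@H](Oc2ccc(C=O)cc2Br)[C@H](O)CO[Si](C)(C)C(C)(C)C)ccc1OCc1ccccc1
F5 | step 4 | (2R,3R)-2-[4-(benzyloxy)-3-methoxyphenyl]-3-{[(tert-butyldimethylsilyl)oxy]methyl}-2,3-dihydro-1,4-benzodioxine-6-carbaldehyde | COc1cc([C@H]2Oc3ccc(C=O)cc3O[C@@H]2CO[Si](C)(C)C(C)(C)C)ccc1OCc1ccccc1
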